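## Structural features

The target is a linear meta-terphenyl made of three phloroglucinol rings. Ring A (position A6) is bonded to B1 and ring C (position C1) to B3 of the central ring B, so the oxygen on B2 lies between the two outer rings. Ring B is pentasubstituted, not hexasubstituted: B2, B4 and B6 carry oxygen, B1 and B3 carry the aryl groups, and B5 carries hydrogen. There is no stereocentre; the only possible stereo-element is the A6–B1 axis, which has four ortho oxygens and is not defined in the structure. Apart from the sulfate on the oxygen of A1, the molecule has a twofold axis through B2 and B5, so rings A and C are the same 2,4,6-trioxygenated aryl group. The fragile parts are the aryl hydrogen sulfate (lost with acids, Lewis acids or heat) and the nonaphenol core (air oxidation, C-alkylation), so the last step must be near-neutral and reductive. The real difficulty is twofold: both biaryl bonds join carbons that each have two ortho oxygens, a poor setting for cross-coupling, and one phenolic oxygen out of nine must be told apart from the other eight. The key step exploits the pattern of ring B: carbons B2, B3, B4 and B5 with the oxygens on B2 and B4 map onto a 4-aryl-3-alkoxycyclobutenone, and B1 and B6 with the oxygen on B6 map onto an aryl siloxyalkyne.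

## Logic of the disconnections

**31 to 30.** Eight benzylic C–O bonds and the C–O bond of the trichloroethyl ester are cut. Only a reductive, buffered end-game suits the sulfate and the air-sensitive polyphenol. The gain is that all nine masks fall in one operation. The demand is that transfer hydrogenolysis fragments the trichloroethyl group and leaves the aryl O–S bond intact.

**30 to 29.** The S–O bond at position A1 is cut. Installing the sulfate late, as a neutral diester, keeps every earlier intermediate an ordinary polyether. The demand is that 29 has exactly one free hydroxyl.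

**29 to 28 to 26.** The acetal C–O bond at A1 and the benzyl C–O bonds at B2 and B6 are cut. The annulation leaves B2 as a phenol and B6 as a silyl ether, and both must be capped before A1 is unmasked. The gain is a direct link to the annulation product 26. The demands are etherification of the hindered B2 phenol and acetal cleavage that spares benzyl ethers.

**26 to 15 plus 21 (key).** Bonds B1–B2 and B5–B6 are cut. Neither crowded biaryl bond is then made by coupling: B1 arrives as an alkyne carbon and B3 as the sp3 carbon of the four-membered ring. The two halves are of similar size and both derive from 1. The demands are thermal ring opening of 15, a regioselective [2+2] step and no diversion of the vinylketene.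

The design of 21 differs from one that carries the sulfate through the annulation as a trichloroethyl diester. The strong bases needed for the ynolate would dehydrochlorinate that group or attack sulfur. Adding it afterwards would require a free phenol ortho to the ynol ether, which is set up to add across it to a benzofuranone. The oxygen at A1 is therefore an acetal (MOM) in 21, and the other two oxygens of ring A are benzyl ethers.

**21 to 18 to 17 to 16 to 1.** The O–Si bond and the C(sp)–O bond are cut (oxygen transfer to an acetylide). The triple bond is traced to the formyl group plus one carbon from 3, and the acetal and two benzyl ethers to the free phenols of 1. The gain is a four-step branch from a commercial aldehyde. The demands are that two of three hydroxyls are benzylated selectively and that the ynol ether survives isolation.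

**15 to 7 plus 12.** Ring bonds C1–C2 and C3–C4 of the cyclobutenone are cut (ketene 14 plus ynol ether). This cycloaddition places the aryl group at C4 and the alkoxy group at C3 directly. The benzyl group must come with the ynol ether. Exchanging a simpler alkoxy group on the finished ring would pass through a 2-arylcyclobutane-1,3-dione, whose enol lies toward the aryl-bearing carbon, so re-alkylation would give the 2-aryl isomer and not 15. The demands are ketene generation without electrophilic attack on the electron-rich ring and cold handling of 12.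

**7 to 4 to 2 to 1, and 12 to 8 plus 9.** In 7 the carboxyl C–O bonds are cut (oxidation of the alkyne terminus of 4), 4 is traced to aldehyde 2, and 2 to 1. In 12 the O–C(sp) bond is cut, giving an alkoxide and a C2 electrophile. Both ynolate steps use the same chemistry, so one set of operations serves both branches.

## Other disconnections considered

**Alternative 1:** The cut is in the outer rings. At position A1 of ring A and position C2 of ring C the two ring bonds of each carbinol carbon are broken (A1–A2, A1–A6, C1–C2, C2–C3), and that carbon is traced to CO. The precursor is compound A1, a tribenzylated ring B core with two identical arms –CH=C(OBn)–CH(OAc)–C≡CH at B1 and B3. Forward, [Rh(CO)2Cl]2 (monovalent rhodium) under CO should effect a 1,2-acetoxy shift and a carbonylative (5+1) closure in each arm. This would give compound A2, with a free hydroxyl ortho and an acetate para to each biaryl bond.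

- In its favour: it is two-directional and uses the latent twofold symmetry. Both outer rings form in one operation, and the two free hydroxyls are exactly the equivalent sites where one sulfate is wanted. On symmetry use and probable step count it is the better plan.
- It also avoids biaryl coupling, where it is the equal of the chosen plan.
- Against it: the two hydroxyls of compound A2 are equivalent, so monosulfation is statistical. The (5+1) reaction must run twice in one molecule on benzyl enol ethers attached to a di-ortho-substituted arene, with a defined alkene geometry and under CO.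
- Comparison: the chosen plan marks position A1 from the start and has no statistical step. Mechanistically it is a metal-free thermal cascade, but it builds the crowded inner ring whereas Alternative 1 builds the outer ones.

**Alternative 2:** The cut is bond C2–C3 of ring C. The precursor is compound A3, a 3-aryl-4-hydroxy-6-methylpyran-2-one whose aryl group is the finished A–B biaryl. Forward, Mg(OMe)2 should open the lactone to a chelated diketo ester, and NaOMe in hot methanol should close the methyl-derived carbanion onto the ester carbon. This would give compound A4, with ring C as a free triol.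

- In its favour: the closure is biomimetic, the reagents are cheap and robust, and no strained or moisture-sensitive intermediate is needed. On reagent robustness it is the equal or the better of the chosen plan.
- Against it: only one ring bond is formed. The A6–B1 bond and the aryl–pyranone bond must be made earlier by coupling at di-ortho-substituted carbons. The ester carbon attacked sits next to the carbon bearing the bulky aryl group, and relactonisation and retro-Claisen cleavage compete.
- Compound A4 also exposes three phenols on a phloroglucinol ring, which must be benzylated (with a risk of C-benzylation) before position A1 can be unmasked.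
- Comparison: the chosen plan forms two ring bonds, is convergent and needs no biaryl coupling. Alternative 2 is linear and probably longer.

**Alternative 3:** The cut is at the unhindered carbon of ring B: bonds B4–B5 and B5–B6. The precursors are compound A5, a dimethyl 2,4-diaryl-3-oxopentanedioate, and compound A6, the lithium enolate of tert-butyl acetate used in excess. Forward, the enolate carbon should be acylated twice by the two ester groups to give compound A7, a tert-butyl 3,5-diaryl-2,4,6-trihydroxybenzoate.

- In its favour: the ring closes far from the congested B1–B2–B3 sector. Both biaryl bonds come from arylacetic ester α-carbons, so no biaryl coupling is needed, which equals the chosen plan. The ester on B5 blocks C-alkylation during later benzylation, where it is the better plan.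
- Against it: compound A5 is a doubly activated keto diester that the enolate will deprotonate first, leaving poorly electrophilic ester groups. Two Claisen acylations must then occur next to di-ortho-substituted aryl groups.
- The ester on B5 has to be removed afterwards, three hindered hydroxyls of ring B need benzylation, and compound A5 itself requires a crossed condensation of two different arylacetates.
- Comparison: both plans are convergent and form two ring bonds. The chosen plan delivers ring B with its three oxygens already differentiated and no extra carbon, and is probably a few steps shorter.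

Key step: step 10

Remark: the structure carries no descriptor for the A6–B1 axis, so the compound is taken as undefined (racemic or rotating) about that axis and no control is attempted.
Remark: the hydrogen sulfate 31 is written in its neutral form; from step 14 it would be handled as its ammonium salt.

## Route

Step 1
Reactants: 1 2,4,6-trihydroxybenzaldehyde
Product: 2 2,4,6-tris(benzyloxy)benzaldehyde
Conditions: BnBr (3.6 equiv), K2CO3, DMF, 60 °C
Reagents that add atoms: benzyl bromide, BrCc1ccccc1
Why: Williamson etherification; the formyl group lowers the nucleophilicity of the ring carbons, so O-benzylation should dominate over C-benzylation, and excess reagent with heat forces the hydrogen-bonded ortho hydroxyl.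

Step 2
Reactants: 2 2,4,6-tris(benzyloxy)benzaldehyde; 3 dimethyl (1-diazo-2-oxopropyl)phosphonate
Product: 4 1,3,5-tris(benzyloxy)-2-ethynylbenzene
Conditions: 3 (1.5 equiv), K2CO3, MeOH–THF, 0 → 25 °C
Reagents that add atoms: none
Why: Seyferth–Gilbert homologation in the Ohira–Bestmann modification; methanolysis of 3 releases the diazomethylphosphonate anion, which olefinates the aldehyde, and loss of N2 with 1,2-shift gives the terminal alkyne under mild base.

Step 3
Reactants: 4 1,3,5-tris(benzyloxy)-2-ethynylbenzene
Product: 7 [2,4,6-tris(benzyloxy)phenyl]acetic acid, via lithium arylacetylide 5 (not isolated), via lithium ynolate 6 (not isolated)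
Conditions: n-BuLi, THF, −78 °C; LiOOt-Bu (from t-BuOOH and LiN(SiMe3)2), −78 → 0 °C; then H2O, 0 → 25 °C; 1 M HCl to pH 3
Reagents that add atoms: tert-butyl hydroperoxide, CC(C)(C)OO; water, O
Why: Oxidation of a lithium acetylide with lithium tert-butyl peroxide (the acetylide carbon attacks the peroxide oxygen and tert-butoxide leaves) gives ynolate 6; C-protonation by water gives the arylketene, which hydroxide traps as the arylacetate.

Step 4
Reactants: 8 benzyl alcohol; 9 trichloroethylene
Product: 12 benzyl ethynyl ether, via benzyl 1,2-dichlorovinyl ether 10 (not isolated), via lithium benzyloxyacetylide 11 (not isolated)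
Conditions: KH, THF, 0 °C; 9, −50 → 25 °C; n-BuLi (2.5 equiv), −78 → −40 °C; MeOH, −78 °C; cold work-up, kept as a solution at −20 °C
Reagents that add atoms: none
Why: The alkoxide adds to dichloroacetylene formed in situ from 9 (anti addition gives the E enol ether 10); n-BuLi then dehydrochlorinates and exchanges Li for Cl to give 11, which is protonated cold. Benzyl alkynyl ethers rearrange sigmatropically only on warming, so 12 is kept cold.

Step 5
Reactants: 7 [2,4,6-tris(benzyloxy)phenyl]acetic acid; 12 benzyl ethynyl ether
Product: 15 rac-3-(benzyloxy)-4-[2,4,6-tris(benzyloxy)phenyl]cyclobut-2-en-1-one, via arylacetyl chloride 13 (not isolated), via arylketene 14 (not isolated)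
Conditions: 1-chloro-N,N,2-trimethylprop-1-en-1-amine, CH2Cl2, 0 → 25 °C; then slow addition to 12 (3 equiv), Et3N, CH2Cl2, 0 → 25 °C
Reagents that add atoms: none
Why: The α-chloroenamine gives acid chloride 13 under neutral conditions (oxalyl chloride or Vilsmeier-type reagents could attack the electron-rich ring), and Et3N dehydrochlorinates it to ketene 14. Ketene–ynol ether [2+2] cycloaddition follows: the nucleophilic CH terminus of 12 bonds to the ketene carbonyl carbon, which places benzyloxy at C3 and the aryl group at C4. The C4 stereocentre forms racemic and is erased in step 10.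

Step 6
Reactants: 1 2,4,6-trihydroxybenzaldehyde
Product: 16 2,4-bis(benzyloxy)-6-hydroxybenzaldehyde
Conditions: BnBr (2.05 equiv), K2CO3 (2.2 equiv), DMF, 0 → 25 °C
Reagents that add atoms: benzyl bromide, BrCc1ccccc1
Why: Williamson etherification with two equivalents; the para hydroxyl and one ortho hydroxyl react, while the last ortho hydroxyl is held in a hydrogen bond to the formyl oxygen and is the least nucleophilic.

Step 7
Reactants: 16 2,4-bis(benzyloxy)-6-hydroxybenzaldehyde
Product: 17 2,4-bis(benzyloxy)-6-(methoxymethoxy)benzaldehyde
Conditions: NaH, DMF, 0 °C; MOMCl, 0 → 25 °C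
Reagents that add atoms: chloromethyl methyl ether, COCCl
Why: O-alkylation of the sodium phenoxide; the acetal survives the strong bases and the heating that follow and can later be removed with acid without touching benzyl ethers.

Step 8
Reactants: 17 2,4-bis(benzyloxy)-6-(methoxymethoxy)benzaldehyde; 3 dimethyl (1-diazo-2-oxopropyl)phosphonate
Product: 18 1,5-bis(benzyloxy)-2-ethynyl-3-(methoxymethoxy)benzene
Conditions: 3 (1.5 equiv), K2CO3, MeOH–THF, 0 → 25 °C
Reagents that add atoms: none
Why: Seyferth–Gilbert homologation (Ohira–Bestmann modification), as in step 2; the acetal and benzyl ethers are inert to K2CO3 in methanol.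

Step 9
Reactants: 18 1,5-bis(benzyloxy)-2-ethynyl-3-(methoxymethoxy)benzene
Product: 21 {[2,4-bis(benzyloxy)-6-(methoxymethoxy)phenyl]ethynyl}oxy-tri(propan-2-yl)silane, via lithium arylacetylide 19 (not isolated), via lithium ynolate 20 (not isolated)
Conditions: n-BuLi, THF, −78 °C; LiOOt-Bu (from t-BuOOH and LiN(SiMe3)2), −78 → 0 °C; i-Pr3SiOTf, −78 → 0 °C; pentane work-up, Et3N-washed silica
Reagents that add atoms: tert-butyl hydroperoxide, CC(C)(C)OO; triisopropylsilyl trifluoromethanesulfonate, CC(C)[Si](OS(=O)(=O)C(F)(F)F)(C(C)C)C(C)C
Why: Acetylide oxidation to ynolate 20 as in step 3, then O-silylation; the bulky silyl triflate reacts at oxygen (small silyl chlorides give C-silyl ketenes) and the triisopropylsilyl ynol ether should tolerate quick chromatography on base-washed silica.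

Step 10
Reactants: 15 rac-3-(benzyloxy)-4-[2,4,6-tris(benzyloxy)phenyl]cyclobut-2-en-1-one; 21 {[2,4-bis(benzyloxy)-6-(methoxymethoxy)phenyl]ethynyl}oxy-tri(propan-2-yl)silane
Product: 26 terphenyl phenol (ring B: OH at B2; OBn at B4; OSi(i-Pr)3 at B6; ring A on B1 with OCH2OMe at A1 and OBn at A3 and A5; ring C on B3 with OBn at C2, C4 and C6), via vinylketene 22 (not isolated), via alkenylcyclobutenone 23 (not isolated), via dienylketene 24 (not isolated), via cyclohexadienone 25 (not isolated)
Conditions: 21 (1.3 equiv), toluene (0.2 M), 80 °C then 110 °C, sealed tube, argon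
Reagents that add atoms: none
Why: Danheiser benzannulation in its thermal cyclobutenone/siloxyalkyne form, a known reaction type applied here to a more crowded pair. Heating opens 15 by 4π electrocyclic cleavage to vinylketene 22, and the polarised alkyne 21 adds across the ketene C=C in a [2+2] cycloaddition: its aryl-bearing β-carbon bonds to the ketene carbonyl carbon (bond B1–B2) and its oxygen-bearing carbon to the ketene α-carbon (bond B5–B6), giving 23. A second 4π opening gives dienylketene 24, and ring B is closed by thermal disrotatory 6π electrocyclisation (re-forming B2–B3) to dienone 25, which tautomerises to phenol 26. The regiochemistry needed is secured by the match between the nucleophilic β-carbon of the ynol ether and the electrophilic ketene carbon; the reverse orientation would put two oxygens on adjacent carbons. Electrocyclisation of 22 onto ring C is unproductive because both ortho positions carry benzyloxy groups and no hydrogen is available for aromatisation to a naphthol; the excess of 21 suppresses ketene dimerisation. No stereocentre is set: the sp3 carbons of 15, 23 and 25 become aromatic, and the A6–B1 axis forms without control. The B2 phenol, flanked by two 2,6-dioxygenated aryl groups, should be too hindered to be acylated by further ketene.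

Step 11
Reactants: 26 terphenyl phenol
Product: 28 octabenzyl ether (OBn at A3, A5, B2, B4, B6, C2, C4 and C6; OCH2OMe at A1), via B2 benzyl ether 27 (not isolated)
Conditions: BnBr (4 equiv), Cs2CO3, DMF, 50 °C; then CsF, 25 → 40 °C
Reagents that add atoms: benzyl bromide, BrCc1ccccc1
Why: Williamson benzylation of the hindered B2 caesium phenoxide, then fluoride cleavage of the aryl silyl ether with in situ benzylation of the B6 phenoxide. Capping B2 first avoids a ring B bis-phenoxide that could C-benzylate at B5.

Step 12
Reactants: 28 octabenzyl ether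
Product: 29 phenol with the free hydroxyl at A1 (eight benzyl ethers)
Conditions: HCl (conc., 5 equiv), MeOH–THF, 45 °C
Reagents that add atoms: none
Why: Acid-catalysed acetal cleavage by transacetalisation with methanol; aryl benzyl ethers are stable to dilute HCl in methanol.

Step 13
Reactants: 29 phenol with the free hydroxyl at A1
Product: 30 aryl 2,2,2-trichloroethyl sulfate at A1 (eight benzyl ethers)
Conditions: Cl3CCH2OSO2Cl (1.5 equiv), Et3N, DMAP, THF, 0 → 25 °C
Reagents that add atoms: 2,2,2-trichloroethyl chlorosulfate, ClC(Cl)(Cl)COS(=O)(=O)Cl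
Why: DMAP-mediated sulfuryl transfer to the only free phenol gives the sulfate as a neutral, chromatographable diester.

Step 14
Reactants: 30 aryl 2,2,2-trichloroethyl sulfate
Product: 31 target, 2-[2,4,6-trihydroxy-3-(2,4,6-trihydroxyphenyl)phenyl]-3,5-dihydroxyphenyl hydrogen sulfate
Conditions: 10% Pd/C, HCO2NH4 (excess), MeOH–THF (degassed), 25 °C; filtration under argon
Reagents that add atoms: none
Why: Catalytic transfer hydrogenolysis cleaves the eight benzyl ethers, and reductive fragmentation of the trichloroethyl group (C–Cl insertion, then β-elimination) frees the sulfate monoester. As its ammonium salt this should be stable to the catalyst, and the formate buffers the HCl formed.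

## Compound list

1 | 2,4,6-trihydroxybenzaldehyde | O=Cc1c(O)cc(O)cc1O | starting material
2 | 2,4,6-tris(benzyloxy)benzaldehyde | O=Cc1c(OCc2ccccc2)cc(OCc2ccccc2)cc1OCc1ccccc1 | intermediate
3 | dimethyl (1-diazo-2-oxopropyl)phosphonate | CC(=O)C(=[N+]=[N-])P(=O)(OC)OC | starting material
4 | 1,3,5-tris(benzyloxy)-2-ethynylbenzene | C#Cc1c(OCc2ccccc2)cc(OCc2ccccc2)cc1OCc1ccccc1 | intermediate
5 | lithium [2,4,6-tris(benzyloxy)phenyl]acetylide | [Li]C#Cc1c(OCc2ccccc2)cc(OCc2ccccc2)cc1OCc1ccccc1 | intermediate (not isolated)
6 | lithium 2-[2,4,6-tris(benzyloxy)phenyl]ethynolate | [Li+].[O-]C#Cc1c(OCc2ccccc2)cc(OCc2ccccc2)cc1OCc1ccccc1 | intermediate (not isolated)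
7 | [2,4,6-tris(benzyloxy)phenyl]acetic acid | OC(=O)Cc1c(OCc2ccccc2)cc(OCc2ccccc2)cc1OCc1ccccc1 | intermediate
8 | benzyl alcohol | OCc1ccccc1 | starting material
9 | trichloroethylene | ClC=C(Cl)Cl | starting material
10 | benzyl (E)-1,2-dichloroethenyl ether | Cl/C=C(Cl)\OCc1ccccc1 | intermediate (not isolated)
11 | lithium (benzyloxy)acetylide | [Li]C#COCc1ccccc1 | intermediate (not isolated)
12 | benzyl ethynyl ether | C#COCc1ccccc1 | intermediate
13 | [2,4,6-tris(benzyloxy)phenyl]acetyl chloride | O=C(Cl)Cc1c(OCc2ccccc2)cc(OCc2ccccc2)cc1OCc1ccccc1 | intermediate (not isolated)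
14 | [2,4,6-tris(benzyloxy)phenyl]ketene | O=C=Cc1c(OCc2ccccc2)cc(OCc2ccccc2)cc1OCc1ccccc1 | intermediate (not isolated)
15 | rac-3-(benzyloxy)-4-[2,4,6-tris(benzyloxy)phenyl]cyclobut-2-en-1-one | O=C1C=C(OCc2ccccc2)C1c1c(OCc2ccccc2)cc(OCc2ccccc2)cc1OCc1ccccc1 | intermediate
16 | 2,4-bis(benzyloxy)-6-hydroxybenzaldehyde | O=Cc1c(O)cc(OCc2ccccc2)cc1OCc1ccccc1 | intermediate
17 | 2,4-bis(benzyloxy)-6-(methoxymethoxy)benzaldehyde | COCOc1cc(OCc2ccccc2)cc(OCc2ccccc2)c1C=O | intermediate
18 | 1,5-bis(benzyloxy)-2-ethynyl-3-(methoxymethoxy)benzene | COCOc1cc(OCc2ccccc2)cc(OCc2ccccc2)c1C#C | intermediate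
19 | lithium [2,4-bis(benzyloxy)-6-(methoxymethoxy)phenyl]acetylide | COCOc1cc(OCc2ccccc2)cc(OCc2ccccc2)c1C#C[Li] | intermediate (not isolated)
20 | lithium 2-[2,4-bis(benzyloxy)-6-(methoxymethoxy)phenyl]ethynolate | COCOc1cc(OCc2ccccc2)cc(OCc2ccccc2)c1C#C[O-].[Li+] | intermediate (not isolated)
21 | {[2,4-bis(benzyloxy)-6-(methoxymethoxy)phenyl]ethynyl}oxy-tri(propan-2-yl)silane | COCOc1cc(OCc2ccccc2)cc(OCc2ccccc2)c1C#CO[Si](C(C)C)(C(C)C)C(C)C | intermediate
22 | (3Z)-3-(benzyloxy)-4-[2,4,6-tris(benzyloxy)phenyl]buta-1,3-dien-1-one | O=C=C/C(OCc1ccccc1)=C/c1c(OCc2ccccc2)cc(OCc2ccccc2)cc1OCc1ccccc1 | intermediate (not isolated)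
23 | rac-2-[2,4-bis(benzyloxy)-6-(methoxymethoxy)phenyl]-4-{(Z)-1-(benzyloxy)-2-[2,4,6-tris(benzyloxy)phenyl]ethenyl}-3-(triisopropylsiloxy)cyclobut-2-en-1-one | O=C1C(c2c(OCOC)cc(OCc3ccccc3)cc2OCc2ccccc2)=C(O[Si](C(C)C)(C(C)C)C(C)C)C1/C(OCc1ccccc1)=C/c1c(OCc2ccccc2)cc(OCc2ccccc2)cc1OCc1ccccc1 | intermediate (not isolated)
24 | (3E,5Z)-2-[2,4-bis(benzyloxy)-6-(methoxymethoxy)phenyl]-5-(benzyloxy)-3-(triisopropylsiloxy)-6-[2,4,6-tris(benzyloxy)phenyl]hexa-1,3,5-trien-1-one | O=C=C(c1c(OCOC)cc(OCc2ccccc2)cc1OCc1ccccc1)/C(O[Si](C(C)C)(C(C)C)C(C)C)=C\C(OCc1ccccc1)=C\c1c(OCc2ccccc2)cc(OCc2ccccc2)cc1OCc1ccccc1 | intermediate (not isolated)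
25 | rac-2-[2,4-bis(benzyloxy)-6-(methoxymethoxy)phenyl]-5-(benzyloxy)-3-(triisopropylsiloxy)-6-[2,4,6-tris(benzyloxy)phenyl]cyclohexa-2,4-dien-1-one | O=C1C(c2c(OCOC)cc(OCc3ccccc3)cc2OCc2ccccc2)=C(O[Si](C(C)C)(C(C)C)C(C)C)C=C(OCc2ccccc2)C1c1c(OCc2ccccc2)cc(OCc2ccccc2)cc1OCc1ccccc1 | intermediate (not isolated)
26 | terphenyl phenol: OH at B2, OBn at B4, OSi(i-Pr)3 at B6; ring A (OCH2OMe at A1, OBn at A3 and A5) on B1; ring C (OBn at C2, C4, C6) on B3; axis not controlled | COCOc1cc(OCc2ccccc2)cc(OCc2ccccc2)c1-c1c(O[Si](C(C)C)(C(C)C)C(C)C)cc(OCc2ccccc2)c(-c2c(OCc3ccccc3)cc(OCc3ccccc3)cc2OCc2ccccc2)c1O | intermediate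
27 | as 26 with OBn at B2 (silyl ether at B6 kept) | COCOc1cc(OCc2ccccc2)cc(OCc2ccccc2)c1-c1c(O[Si](C(C)C)(C(C)C)C(C)C)cc(OCc2ccccc2)c(-c2c(OCc3ccccc3)cc(OCc3ccccc3)cc2OCc2ccccc2)c1OCc1ccccc1 | intermediate (not isolated)
28 | octabenzyl ether: OBn at A3, A5, B2, B4, B6, C2, C4, C6; OCH2OMe at A1 | COCOc1cc(OCc2ccccc2)cc(OCc2ccccc2)c1-c1c(OCc2ccccc2)cc(OCc2ccccc2)c(-c2c(OCc3ccccc3)cc(OCc3ccccc3)cc2OCc2ccccc2)c1OCc1ccccc1 | intermediate
29 | as 28 with free OH at A1 | Oc1cc(OCc2ccccc2)cc(OCc2ccccc2)c1-c1c(OCc2ccccc2)cc(OCc2ccccc2)c(-c2c(OCc3ccccc3)cc(OCc3ccccc3)cc2OCc2ccccc2)c1OCc1ccccc1 | intermediate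
30 | as 29 with OSO2OCH2CCl3 at A1 | ClC(Cl)(Cl)COS(=O)(=O)Oc1cc(OCc2ccccc2)cc(OCc2ccccc2)c1-c1c(OCc2ccccc2)cc(OCc2ccccc2)c(-c2c(OCc3ccccc3)cc(OCc3ccccc3)cc2OCc2ccccc2)c1OCc1ccccc1 | intermediate
31 | 2-[2,4,6-trihydroxy-3-(2,4,6-trihydroxyphenyl)phenyl]-3,5-dihydroxyphenyl hydrogen sulfate | O=S(=O)(O)Oc1cc(O)cc(O)c1-c1c(O)cc(O)c(-c2c(O)cc(O)cc2O)c1O | target

## Step count and least certain steps

Total: 14 steps. Longest linear sequence: 9 steps (1, 2, 3, 5, 10, 11, 12, 13, 14, or equally 6, 7, 8, 9, 10 to 14). Commercial inputs are 1, 3, 8, 9, benzyl bromide, chloromethyl methyl ether, tert-butyl hydroperoxide, triisopropylsilyl triflate and 2,2,2-trichloroethyl chlorosulfate.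

**Step 10 (key).** The most likely failure is a slow [2+2] step at the alkyne carbon that carries the 2,6-dioxygenated ring. Thermal silyl migration in 21 (to a silylketene) or dimerisation of ketene 22 could then outrun annulation at the temperature needed to open 15. The fallback generates the same vinylketene at room temperature by photochemical Wolff rearrangement. It sets out from 2. Horner–Wadsworth–Emmons olefination with methyl (benzyloxy)(dimethoxyphosphoryl)acetate would give methyl 2-(benzyloxy)-3-[2,4,6-tris(benzyloxy)phenyl]prop-2-enoate F1. LiOH would give the acid F2. The acid chloride (α-chloroenamine) and diazomethane would give 3-(benzyloxy)-1-diazo-4-[2,4,6-tris(benzyloxy)phenyl]but-3-en-2-one F3. Irradiation of F3 with 21 at 20 °C, then brief warming to 60–80 °C, passes through 22 and returns to the route at 26.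

**Step 5.** Loss of the ynol ether is the main risk: acid-promoted hydration by the ammonium salt or sigmatropic rearrangement on warming. Ketene 14 may also dimerise, and 13 may lactonise with loss of a benzyl group. The fallback is amine-free, low-temperature ketene generation, setting out from 2. Pinnick oxidation would give 2,4,6-tris(benzyloxy)benzoic acid F4. The acid chloride and diazomethane would give 2-diazo-1-[2,4,6-tris(benzyloxy)phenyl]ethan-1-one F5. Photochemical Wolff rearrangement of F5 at −20 °C in the presence of 12 gives 14 and returns at 15.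

**Step 9.** Oxygen transfer to the hindered, electron-rich acetylide may be incomplete, and the ynol ether may hydrolyse during isolation. The fallback is a Kowalski ester homologation from 17. Pinnick oxidation would give 2,4-bis(benzyloxy)-6-(methoxymethoxy)benzoic acid F6, and MeI with K2CO3 the methyl ester F7. LiCHBr2 (from CH2Br2 and lithium 2,2,6,6-tetramethylpiperidide) and then n-BuLi would deliver ynolate 20. Silylation as before returns at 21, which could be taken into step 10 without chromatography.

**Step 11.** Etherification at B2 may stall between the two flanking aryl groups, or C-benzylation at B5 may intrude. The fallback leaves B2 free and relies on the same hindrance later. It sets out from 26. Bu4NF, then BnBr and K2CO3 at 25 °C, would give the B6 benzyl ether with free B2 hydroxyl F8. HCl in methanol would give the A1,B2-diol F9. One equivalent of Cl3CCH2OSO2Cl should sulfate the exposed A1 hydroxyl to give the trichloroethyl sulfate F10. The conditions of step 14 then return at 31.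

**Step 14.** Stepwise hydrodechlorination of the CCl3 group could give an ester that no longer fragments. Debenzylation of eight ethers may be incomplete, and desulfation may occur if the HCl is not buffered. The fallback avoids the diester and sets out from 29. SO3·pyridine would give the aryl sulfate monoester F11 (handled as its pyridinium or sodium salt). Hydrogenolysis with H2 and Pd(OH)2/C in buffered MeOH–THF returns at 31.

## Further compounds

F1 | step 10 | methyl 2-(benzyloxy)-3-[2,4,6-tris(benzyloxy)phenyl]prop-2-enoate (alkene geometry immaterial) | COC(=O)C(OCc1ccccc1)=Cc1c(OCc2ccccc2)cc(OCc2ccccc2)cc1OCc1ccccc1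
F2 | step 10 | 2-(benzyloxy)-3-[2,4,6-tris(benzyloxy)phenyl]prop-2-enoic acid | OC(=O)C(OCc1ccccc1)=Cc1c(OCc2ccccc2)cc(OCc2ccccc2)cc1OCc1ccccc1
F3 | step 10 | 3-(benzyloxy)-1-diazo-4-[2,4,6-tris(benzyloxy)phenyl]but-3-en-2-one | [N-]=[N+]=CC(=O)C(OCc1ccccc1)=Cc1c(OCc2ccccc2)cc(OCc2ccccc2)cc1OCc1ccccc1
F4 | step 5 | 2,4,6-tris(benzyloxy)benzoic acid | OC(=O)c1c(OCc2ccccc2)cc(OCc2ccccc2)cc1OCc1ccccc1
F5 | step 5 | 2-diazo-1-[2,4,6-tris(benzyloxy)phenyl]ethan-1-one | [N-]=[N+]=CC(=O)c1c(OCc2ccccc2)cc(OCc2ccccc2)cc1OCc1ccccc1
F6 | step 9 | 2,4-bis(benzyloxy)-6-(methoxymethoxy)benzoic acid | COCOc1cc(OCc2ccccc2)cc(OCc2ccccc2)c1C(=O)O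
F7 | step 9 | methyl 2,4-bis(benzyloxy)-6-(methoxymethoxy)benzoate | COCOc1cc(OCc2ccccc2)cc(OCc2ccccc2)c1C(=O)OC
F8 | step 11 | terphenyl with free OH at B2, OBn at B4 and B6, OCH2OMe at A1, other oxygens benzylated | COCOc1cc(OCc2ccccc2)cc(OCc2ccccc2)c1-c1c(OCc2ccccc2)cc(OCc2ccccc2)c(-c2c(OCc3ccccc3)cc(OCc3ccccc3)cc2OCc2ccccc2)c1O
F9 | step 11 | terphenyl diol with free OH at A1 and B2, seven benzyl ethers | Oc1cc(OCc2ccccc2)cc(OCc2ccccc2)c1-c1c(OCc2ccccc2)cc(OCc2ccccc2)c(-c2c(OCc3ccccc3)cc(OCc3ccccc3)cc2OCc2ccccc2)c1O
F10 | step 11 | as F9 with OSO2OCH2CCl3 at A1, free OH at B2 | ClC(Cl)(Cl)COS(=O)(=O)Oc1cc(OCc2ccccc2)cc(OCc2ccccc2)c1-c1c(OCc2ccccc2)cc(OCc2ccccc2)c(-c2c(OCc3ccccc3)cc(OCc3ccccc3)cc2OCc2ccccc2)c1O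
F11 | step 14 | octabenzyl terphenyl hydrogen sulfate at A1 | OS(=O)(=O)Oc1cc(OCc2ccccc2)cc(OCc2ccccc2)c1-c1c(OCc2ccccc2)cc(OCc2ccccc2)c(-c2c(OCc3ccccc3)cc(OCc3ccccc3)cc2OCc2ccccc2)c1OCc1ccccc1
A1 | alternative 1 | 2,4,6-tris(benzyloxy)benzene with the arm –CH=C(OBn)–CH(OAc)–C≡CH at B1 and at B3 (mixture of stereoisomers) | C#CC(OC(C)=O)C(OCc1ccccc1)=Cc1c(OCc2ccccc2)cc(OCc2ccccc2)c(C=C(OCc2ccccc2)C(OC(C)=O)C#C)c1OCc1ccccc1
A2 | alternative 1 | terphenyl with free OH at position A1 and position C2, acetates at A3 and C4, benzyl ethers at A5, C6, B2, B4 and B6 | Oc3cc(OC(C)=O)cc(OCc4ccccc4)c3-c1c(OCc4ccccc4)cc(OCc4ccccc4)c(-c2c(O)cc(OC(C)=O)cc2OCc4ccccc4)c1OCc4ccccc4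
A3 | alternative 2 | 3-aryl-4-hydroxy-6-methyl-2H-pyran-2-one, aryl being the A–B biaryl (OCH2OMe at A1, benzyl ethers at A3, A5, B2, B4, B6) | COCOc1cc(OCc2ccccc2)cc(OCc2ccccc2)c1-c1c(OCc2ccccc2)cc(OCc2ccccc2)c(-c2c(O)cc(C)oc2=O)c1OCc1ccccc1
A4 | alternative 2 | terphenyl with ring C as free triol, OCH2OMe at A1, benzyl ethers at A3, A5, B2, B4, B6 | COCOc3cc(OCc4ccccc4)cc(OCc4ccccc4)c3-c1c(OCc4ccccc4)cc(OCc4ccccc4)c(-c2c(O)cc(O)cc2O)c1OCc4ccccc4
A5 | alternative 3 | dimethyl 2-[2,4-bis(benzyloxy)-6-(methoxymethoxy)phenyl]-3-oxo-4-[2,4,6-tris(benzyloxy)phenyl]pentanedioate (mixture of stereoisomers) | COC(=O)C(c1c(OCOC)cc(OCc2ccccc2)cc1OCc1ccccc1)C(=O)C(c1c(OCc2ccccc2)cc(OCc2ccccc2)cc1OCc1ccccc1)C(=O)OC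
A6 | alternative 3 | lithium enolate of tert-butyl acetate | C=C(O[Li])OC(C)(C)C
A7 | alternative 3 | tert-butyl 3-[2,4-bis(benzyloxy)-6-(methoxymethoxy)phenyl]-2,4,6-trihydroxy-5-[2,4,6-tris(benzyloxy)phenyl]benzoate | COCOc3cc(OCc4ccccc4)cc(OCc4ccccc4)c3-c1c(O)c(C(=O)OC(C)(C)C)c(O)c(-c2c(OCc4ccccc4)cc(OCc4ccccc4)cc2OCc4ccccc4)c1O
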